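**Retrosynthetic overview**
1. Endgame: C15 enal from chemoselective allylic oxidation after global desilylation. Before that, the exocyclic methylene comes from a Horner–Wadsworth–Emmons reaction with formaldehyde and the C8 ester from acylation.
2. γ-Lactone (last ring formed): C7–C11 and O6–C12 bonds from an α-face 6,7-epoxy-8-ketone and a phosphonoacetate carbanion. The 8α-OH comes from ketyl reduction.
3. The epoxy ketone comes from a 4-substituted cyclohexenone, which comes from a cis-fused δ-lactone by hydride opening (frees O14 and O15) and 1,3-carbonyl transposition.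
4. Key disconnection C4–C5 (second, temporary ring): enantioselective 6-exo Heck closure of a 2-bromoallyl ester onto one of two enantiotopic enol ethers of an achiral cyclohexa-1,4-diene. This sets C5 and C10 together.
5. The achiral diene comes from Birch reduction of 3,5-dimethoxybenzoic acid (the arene becomes the carbocycle, the first ring), with ipso C–C bond formation to phenyl vinyl sulfoxide as latent vinyl.

**Conventions and assumptions (one line):** elemane numbering (C10 quaternary carbon, C9 CH2, C8 acyloxy carbon, C7/C6 lactone fusion, C5 carries the C4 acrolein unit, C14 = CH2OAc carbon, C15 = CHO carbon; β = face of C14, α = face of the vinyl group); the BINAP enantiomer selects which enol ether reacts; assumed that 2-(hydroxymethyl)acrylic acid is bought.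

**Step 1**
Reactants: 1 3,5-dimethoxybenzoic acid; 2 phenyl vinyl sulfoxide
Product: 4 3,5-dimethoxy-1-[2-(phenylsulfinyl)ethyl]cyclohexa-2,5-diene-1-carboxylic acid, via dilithium dienediolate 3 (not isolated)
Conditions: Li (3.2 equiv), t-BuOH (2 equiv), NH3(l)/THF, −78 °C; isoprene; 2, −78 → −33 °C; NH4Cl
Reagents that add atoms: none
Why: Birch reduction of the benzoate gives dienediolate 3, which forms its new C–C bond only at the ipso carbon (Birch reductive alkylation run as a Michael addition to the vinyl-cation equivalent 2, with t-BuOH protonating the α-sulfinyl carbanion), and no carbon stereocentre arises because 4 keeps a mirror plane.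

**Step 2**
Reactants: 4 dienecarboxylic acid; 5 2,3-dibromopropene
Product: 6 2-bromoallyl 3,5-dimethoxy-1-[2-(phenylsulfinyl)ethyl]cyclohexa-2,5-diene-1-carboxylate
Conditions: K2CO3, DMF, 23 °C
Reagents that add atoms: none
Why: Carboxylate O-alkylation (SN2) takes place only at the allylic bromide, the vinylic C–Br bond is inert, and the basic medium preserves both enol ethers.

**Step 3**
Reactants: 6 2-bromoallyl ester
Product: 8 cis-fused vinylogous ester δ-lactone (C6 ketone; C7=C8 methyl enol ether; 5α-H; 10α-sulfinylethyl), via dienol ether lactone 7 (not isolated)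
Conditions: Pd2(dba)3·CHCl3 (5 mol %), BINAP (12 mol %, enantiomer chosen for the drawn configuration of 7), Ag3PO4 (2 equiv), NMP, 60 °C; filter; TsOH·H2O (10 mol %), MeOH/H2O 50:1, 23 °C
Reagents that add atoms: water O
Why: Proposed new method: oxidative addition of the vinylic C–Br bond to BINAP-ligated zerovalent palladium, bromide abstraction by Ag3PO4, 6-exo syn-carbopalladation of one of the two enantiotopic enol ether double bonds from the face carrying the ester tether (so C4 and C14 end up cis and C5 and C10 are fixed together) and syn β-hydride elimination towards C7 give 7, whose equilibration in wet acidic methanol leaves the enol ether at the less hindered C8, the closest known reaction type being the asymmetric intramolecular Mizoroki–Heck desymmetrisation of Birch-derived cyclohexa-1,4-dienes to cis-decalins.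

**Step 4**
Reactants: 8 sulfoxide δ-lactone
Product: 9 cis-fused vinylogous ester δ-lactone bearing the 10α-vinyl group
Conditions: CaCO3, toluene, 110 °C
Reagents that add atoms: none
Why: Thermal syn-elimination of the sulfoxide (sulfoxide pyrolysis) can only use the C1 hydrogens and so gives the angular vinyl group, which is released after the Heck step because it would otherwise compete as a 6-exo acceptor, and no stereocentre is touched.

**Step 5**
Reactants: 9 vinyl δ-lactone
Product: 10 triol enol ether (C14-OH; C15-OH; C6-OH as an epimer mixture; C7=C8 methyl enol ether)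
Conditions: LiAlH4, THF, 0 → 23 °C; Na2SO4·10H2O quench
Reagents that add atoms: none
Why: Hydride reduction opens the temporary lactone to the C14/C15 diol and reduces the vinylogous ester carbonyl 1,2 (first half of a Stork–Danheiser transposition), the C6 carbinol configuration is irrelevant because it is lost in step 6, and the non-acidic quench keeps the enone masked while hydroxyl groups are free.

**Step 6**
Reactants: 10 triol enol ether
Product: 13 (5β-substituted) cyclohex-6-en-8-one with 14-OAc and 15-OTBS, via C15 monosilyl ether 11 (not isolated), via silyl ether diacetate 12 (not isolated)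
Conditions: TBSCl (1.05 equiv), imidazole, CH2Cl2, −20 °C; Ac2O, Et3N, DMAP, 0 °C; aq. oxalic acid, THF, 0 °C
Reagents that add atoms: tert-butyldimethylsilyl chloride CC(C)(C)[Si](C)(C)Cl; acetic anhydride CC(=O)OC(C)=O; water O
Why: The unhindered allylic primary C15-OH is silylated first, the neopentyl C14-OH and the C6-OH are then acetylated, and mild acid ionises the allylic C6 acetate and hydrolyses the enol ether (Stork–Danheiser 1,3-carbonyl transposition), so the C8 enone appears only when no hydroxyl group is left to add to it.

**Step 7**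
Reactants: 13 enone
Product: 14 6α,7α-epoxy-8-ketone
Conditions: t-BuOOH, DBU, CH2Cl2, 0 °C
Reagents that add atoms: tert-butyl hydroperoxide CC(C)(C)OO
Why: In this Weitz–Scheffer nucleophilic epoxidation the peroxide anion adds to C6 anti to the adjacent β-oriented C5 substituent, which places the oxygen on the α face and sets the final C6 configuration while the isolated alkenes do not react.

**Step 8**
Reactants: 14 epoxy ketone; 15 triethyl phosphonoacetate
Product: 16 trans-fused 11-(diethoxyphosphoryl)-12,6α-lactone 8-ketone (C11 epimer mixture)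
Conditions: 15, LiN(SiMe3)2, THF, −78 °C; add 14, LiClO4, −78 → 23 °C; NH4Cl
Reagents that add atoms: none
Why: Proposed new method: the soft lithium phosphonoacetate carbanion attacks the carbonyl-activated C7 of the lithium-coordinated epoxide from the β face with inversion (its addition to the ketone is reversible and lithium oxido-phosphonates of ketones do not collapse to alkenes at this temperature), and the freed 6α-alkoxide closes onto the ethyl ester after ring flip to give the trans lactone with 7α-H, the closest known reaction types being α-opening of α,β-epoxy ketones by soft nucleophiles and alkylation of phosphonoacetates with α-halo ketones.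

**Step 9**
Reactants: 16 phosphono lactone ketone
Product: 17 8α-alcohol
Conditions: SmI2 (2.5 equiv), THF/H2O 20:1, 0 °C
Reagents that add atoms: none
Why: Single-electron (ketyl) reduction gives the thermodynamically preferred equatorial 8α-alcohol, whereas hydride reagents would be pushed to the α face by the axial β-C14 group and give the 8β-epimer, and esters, the five-membered lactone, the phosphonate and isolated alkenes are not reduced.

**Step 10**
Reactants: 18 2-(hydroxymethyl)acrylic acid
Product: 20 2-[(tert-butyldimethylsilyloxy)methyl]acrylic acid, via bis-silyl derivative 19 (not isolated)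
Conditions: TBSCl (2.2 equiv), imidazole, DMF, 23 °C; K2CO3 (cat.), MeOH/H2O
Reagents that add atoms: tert-butyldimethylsilyl chloride CC(C)(C)[Si](C)(C)Cl
Why: Exhaustive silylation followed by selective solvolysis of the much more labile silyl ester leaves the silyl ether acid (protecting-group chemistry with no stereocentre).

**Step 11**
Reactants: 17 8α-alcohol; 20 silyloxymethyl acrylic acid
Product: 21 8α-[2-(silyloxymethyl)acryloyloxy] phosphono lactone
Conditions: DIC, DMAP, CH2Cl2, 0 → 23 °C
Reagents that add atoms: none
Why: Steglich esterification acylates the only free hydroxyl with retention at C8, and doing this before any carbonate base is used blocks translactonisation from O6 to O8.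

**Step 12**
Reactants: 21 phosphono lactone ester
Product: 22 bis-TBS α-methylene-γ-lactone
Conditions: K2CO3, 37% aq. HCHO, THF, 0 °C
Reagents that add atoms: formaldehyde C=O
Why: Horner–Wadsworth–Emmons olefination of the acidic α-phosphono lactone with formaldehyde installs C13 under conditions that spare the acetate, the acrylate and the silyl ethers and removes the C11 stereocentre.

**Step 13**
Reactants: 22 bis-silyl ether
Product: 23 C15 and side-chain diol
Conditions: HF·pyridine, pyridine/THF, 0 °C
Reagents that add atoms: none
Why: Fluoride-mediated desilylation in a buffered, non-basic medium removes both primary silyl ethers without acyl migration or conjugate addition to the three acceptor alkenes.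

**Step 14**
Reactants: 23 diol
Product: 24 target, 14-acetoxy-8α-[2-(hydroxymethyl)acryloyloxy]-15-oxoelema-1,3,11(13)-trien-12,6α-olide
Conditions: MnO2 (activated, excess), CH2Cl2, 23 °C, monitored
Reagents that add atoms: none
Why: Chemoselective MnO2 allylic oxidation converts the electron-rich 2-alkylallyl alcohol (C15) to the enal much faster than the electron-poor 2-(alkoxycarbonyl)allyl alcohol of the side chain, and since O14 is already acetylated no hemiacetal can form.

**Compound list**
1 | 3,5-dimethoxybenzoic acid | COc1cc(OC)cc(C(=O)O)c1 | starting material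
2 | phenyl vinyl sulfoxide (racemic) | C=CS(=O)c1ccccc1 | starting material
3 | dilithium dienediolate of 1,4-dihydro-3,5-dimethoxybenzoic acid | [Li+].[Li+].COC1=CC(=C([O-])[O-])C=C(OC)C1 | intermediate
4 | 3,5-dimethoxy-1-[2-(phenylsulfinyl)ethyl]cyclohexa-2,5-diene-1-carboxylic acid (mirror-symmetric ring, racemic at sulfur) | OC(=O)C1(CCS(=O)c2ccccc2)C=C(OC)CC(OC)=C1 | intermediate
5 | 2,3-dibromopropene | C=C(Br)CBr | starting material
6 | 2-bromoallyl ester of 4 | C=C(Br)COC(=O)C1(CCS(=O)c2ccccc2)C=C(OC)CC(OC)=C1 | intermediate
7 | cis-fused δ-lactone C14(=O)-O-C15H2-C4(=CH2)-C5 on a 6,8-dimethoxy-6,8-diene; 5α-H, 10α-CH2CH2S(O)Ph, 10β-C14 | O=S(c1ccccc1)CC[C@]1(C(=O)OC2)C=C(OC)C=C(OC)[C@H]1C2=C | intermediate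
8 | same cis-fused δ-lactone with C6 ketone and C7=C8 methyl enol ether | O=S(c1ccccc1)CC[C@]1(C(=O)OC2)CC(OC)=CC(=O)[C@H]1C2=C | intermediate
9 | 10α-vinyl analogue of 8 | C=C[C@]1(C(=O)OC2)CC(OC)=CC(=O)[C@H]1C2=C | intermediate
10 | triol enol ether: 10β-CH2OH, 10α-vinyl, 5β-C(=CH2)CH2OH, C6-OH (epimers), C7=C8(OMe) | C=C[C@]1(CO)CC(OC)=CC(O)[C@H]1C(=C)CO | intermediate
11 | 15-O-TBS ether of 10 | C=C[C@]1(CO)CC(OC)=CC(O)[C@H]1C(=C)CO[Si](C)(C)C(C)(C)C | intermediate
12 | 15-O-TBS 6,14-diacetate of 10 | C=C[C@]1(COC(C)=O)CC(OC)=CC(OC(C)=O)[C@H]1C(=C)CO[Si](C)(C)C(C)(C)C | intermediate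
13 | C8 ketone, C6=C7 enone; 10β-CH2OAc, 10α-vinyl, 5β-C(=CH2)CH2OTBS, 5α-H | C=C[C@]1(COC(C)=O)CC(=O)C=C[C@H]1C(=C)CO[Si](C)(C)C(C)(C)C | intermediate
14 | 6α,7α-epoxide of 13 | C=C[C@]1(COC(C)=O)CC(=O)[C@@H]2O[C@@H]2[C@H]1C(=C)CO[Si](C)(C)C(C)(C)C | intermediate
15 | triethyl phosphonoacetate | CCOC(=O)CP(=O)(OCC)OCC | starting material
16 | trans-fused 12,6α-lactone (6β-H, 7α-H) with 11-P(O)(OEt)2 and C8 ketone | C=C[C@]1(COC(C)=O)CC(=O)[C@H]2C(P(=O)(OCC)OCC)C(=O)O[C@@H]2[C@H]1C(=C)CO[Si](C)(C)C(C)(C)C | intermediate
17 | 8α-alcohol (8β-H) of 16 | C=C[C@]1(COC(C)=O)C[C@H](O)[C@H]2C(P(=O)(OCC)OCC)C(=O)O[C@@H]2[C@H]1C(=C)CO[Si](C)(C)C(C)(C)C | intermediate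
18 | 2-(hydroxymethyl)acrylic acid | C=C(CO)C(=O)O | starting material
19 | TBS ester TBS ether of 18 | C=C(CO[Si](C)(C)C(C)(C)C)C(=O)O[Si](C)(C)C(C)(C)C | intermediate
20 | 2-[(tert-butyldimethylsilyloxy)methyl]acrylic acid | C=C(CO[Si](C)(C)C(C)(C)C)C(=O)O | intermediate
21 | 8α-ester of 17 with 20 | C=C[C@]1(COC(C)=O)C[C@H](OC(=O)C(=C)CO[Si](C)(C)C(C)(C)C)[C@H]2C(P(=O)(OCC)OCC)C(=O)O[C@@H]2[C@H]1C(=C)CO[Si](C)(C)C(C)(C)C | intermediate
22 | bis-TBS ether of 23 (α-methylene-γ-lactone) | C=C[C@]1(COC(C)=O)C[C@H](OC(=O)C(=C)CO[Si](C)(C)C(C)(C)C)[C@H]2C(=C)C(=O)O[C@@H]2[C@H]1C(=C)CO[Si](C)(C)C(C)(C)C | intermediate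
23 | 15-hydroxy precursor (15-CH2OH in place of CHO) | C=C[C@]1(COC(C)=O)C[C@H](OC(=O)C(=C)CO)[C@H]2C(=C)C(=O)O[C@@H]2[C@H]1C(=C)CO | intermediate
24 | CNP0185525.1 | C=C[C@]1(COC(C)=O)C[C@H](OC(=O)C(=C)CO)[C@H]2C(=C)C(=O)O[C@@H]2[C@H]1C(=C)C=O | target

**Totals:** 14 steps in all. The longest linear sequence is 13 steps (steps 1–9 and 11–14).

**Steps most likely to fail**

*Step 3 (asymmetric Heck on an electron-rich bis(enol ether) through an ester tether).* The risks are reversible ionisation of the allylic ester by zerovalent palladium, the unfavourable ester rotamer, the polarity mismatch of the insertion, and drift of the C4=CH2 bond into conjugation with the C6 ketone. The fallback sets out from 4 and comes back at 8, and it reverses the polarity of the ring closure. Acid 4 is esterified with allyl bromide and K2CO3 to the allyl ester F2. The same C4–C5 bond is then closed by an oxidative enol ether/olefin coupling under divalent palladium (Pd(OAc)2, a chiral pyridine-oxazoline ligand, O2, wet DMSO; Kende/Toyota–Ihara cycloalkenylation type). The enol ether carbon C5 attacks the palladium-bound allyl double bond at its inner carbon, and β-hydride elimination gives C4=CH2. Water turns the C6 oxocarbenium ion into the ketone, so 8 forms directly without any equilibration.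

*Step 8 (β-face attack of a bulky carbanion at C7, syn to the C5 substituent, with olefination of the ketone and β-elimination as competitors).* The fallback sets out from 14 and comes back at 22. It sets all three stereocentres by epoxide chemistry and uses a small linear nucleophile.
- Wharton transposition of 14 (N2H4·H2O, cat. AcOH, MeOH) gives the 6α-allylic alcohol F3.
- Hydroxyl-directed epoxidation (VO(acac)2, t-BuOOH) gives the 7α,8α-epoxy alcohol F4.
- Diethyl(ethynyl)aluminium (Et2AlC≡CH, toluene) opens the epoxide at C7 to give the 7β-ethynyl-6α,8α-diol F5.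
- The less hindered 8α-OH is esterified with 20 (DIC, DMAP) to give the alkynol ester F6.
- Palladium-catalysed cyclocarbonylation of the homopropargylic 6α-OH (PdCl2, thiourea, CO 1 atm, acetone) builds the α-methylene lactone of 22 in one operation.

*Step 1 (conjugate addition of the hindered Birch dienediolate to 2, with oligomerisation through the α-sulfinyl carbanion as the competitor).* The fallback sets out from 1 and comes back at 4, and it replaces the Michael addition by an SN2 alkylation. The Birch reduction is run as in step 1, but 3 is quenched with 2-bromoethyl phenyl sulfide, a reactive electrophile through sulfur participation. This gives the sulfide acid F1. F1 is oxidised at sulfur with one equivalent of mCPBA (NaHCO3, CH2Cl2, −78 °C), where sulfide oxidation outruns enol ether epoxidation, to give 4.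

**Further compounds**
F1 | step 1 | 3,5-dimethoxy-1-[2-(phenylsulfanyl)ethyl]cyclohexa-2,5-diene-1-carboxylic acid | OC(=O)C1(CCSc2ccccc2)C=C(OC)CC(OC)=C1
F2 | step 3 | allyl 3,5-dimethoxy-1-[2-(phenylsulfinyl)ethyl]cyclohexa-2,5-diene-1-carboxylate | C=CCOC(=O)C1(CCS(=O)c2ccccc2)C=C(OC)CC(OC)=C1
F3 | step 8 | 6α-hydroxy-7-ene (Wharton product of 14) | C=C[C@]1(COC(C)=O)CC=C[C@H](O)[C@H]1C(=C)CO[Si](C)(C)C(C)(C)C
F4 | step 8 | 7α,8α-epoxy-6α-ol | C=C[C@]1(COC(C)=O)C[C@@H]2O[C@@H]2[C@H](O)[C@H]1C(=C)CO[Si](C)(C)C(C)(C)C
F5 | step 8 | 7β-ethynyl-6α,8α-diol | C=C[C@]1(COC(C)=O)C[C@H](O)[C@@H](C#C)[C@H](O)[C@H]1C(=C)CO[Si](C)(C)C(C)(C)C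
F6 | step 8 | 8α-[2-(silyloxymethyl)acrylate] of F5 | C=C[C@]1(COC(C)=O)C[C@H](OC(=O)C(=C)CO[Si](C)(C)C(C)(C)C)[C@@H](C#C)[C@H](O)[C@H]1C(=C)CO[Si](C)(C)C(C)(C)C
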